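**Retrosynthetic overview**
- The target is reached by late 7‑O‑methylation of (2S)‑5,7‑dihydroxy‑8‑geranylflavanone.
- That flavanone comes from one flask in which both rings are made from two open‑chain partners: an (S)‑δ‑hydroxy α‑oxo ketene dithioacetal (C2–C4a plus C8a) and the dianion of a geranylated acetoacetate (C5–C8).
- Ring order: the pyranone ring C closes first (O1–C8a), then C8–C8a is joined, then ring A closes by a C4a–C5 Claisen cyclization that aromatizes.
- The hydroxy ketene dithioacetal comes from the (S)‑aldol of acetone and benzaldehyde (sets C2) followed by CS2/MeI; the keto ester comes from methyl acetoacetate dianion and geranyl bromide.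

Assumption: commercial geranyl bromide is the (2E) isomer and "geranyl" means (2E)‑3,7‑dimethylocta‑2,6‑dien‑1‑yl; O1, C2 … C8a are flavanone locants.

**Step 1**
Reactants: 1 methyl acetoacetate; 2 geranyl bromide
Product: 3 methyl (6E)‑7,11‑dimethyl‑3‑oxododeca‑6,10‑dienoate
Conditions: NaH (1.1 equiv), THF, 0 °C; n‑BuLi (1.05 equiv), 0 °C; 2 (1.0 equiv), 0 °C → rt; aq HCl
Reagents that add atoms: none
Why: Weiler dianion alkylation, in which the γ‑carbanion of the acetoacetate dianion is the most nucleophilic site and displaces the allylic bromide by SN2 with the E‑alkene retained.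

**Step 2**
Reactants: 4 acetone; 5 benzaldehyde
Product: 6 (4S)‑4‑hydroxy‑4‑phenylbutan‑2‑one
Conditions: (R)‑N‑[(R)‑1‑hydroxy‑4‑methyl‑1,1‑diphenylpentan‑2‑yl]pyrrolidine‑2‑carboxamide (10 mol %), acetone as solvent, −40 °C, 48 h
Reagents that add atoms: none
Why: Direct enamine (proline‑type) aldol reaction; L‑proline‑derived catalysts attack the Re face of ArCHO to give (R), so this D‑prolinamide attacks the Si face through the same hydrogen‑bonded transition state and sets (S) at the carbinol carbon (later C2).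

**Step 3**
Reactants: 6 (4S)‑4‑hydroxy‑4‑phenylbutan‑2‑one
Product: 7 (5S)‑5‑hydroxy‑1,1‑bis(methylsulfanyl)‑5‑phenylpent‑1‑en‑3‑one
Conditions: LiHMDS (2.05 equiv), THF/DMPU, −78 °C; CS2 (1.1 equiv), −78 → −30 °C; MeI (2.2 equiv), −30 → 0 °C; AcOH quench
Reagents that add atoms: carbon disulfide S=C=S; iodomethane CI
Why: Standard α‑oxo ketene dithioacetal synthesis (enolate dithiocarboxylation then double S‑methylation) run on the kinetic methyl‑side enolate of the lithium aldolate, whose alkoxide acts as the internal second base, so the OH ends up free and the carbinol centre is untouched.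

**Step 4**
Reactants: 7 (5S)‑5‑hydroxy‑1,1‑bis(methylsulfanyl)‑5‑phenylpent‑1‑en‑3‑one; 3 methyl (6E)‑7,11‑dimethyl‑3‑oxododeca‑6,10‑dienoate
Product: 10 (2S)‑5,7‑dihydroxy‑8‑geranylflavanone, via methylthio‑dihydropyranone 8 (not isolated), via pyranone keto ester 9 (not isolated)
Conditions: 7, LiHMDS (1.05 equiv), THF, −78 → 0 °C; cannulate into dianion of 3 [3 (1.3 equiv), LDA (2.6 equiv), THF, −78 → 0 °C] at −78 °C, then 0 °C, 2 h; KOt‑Bu (2.5 equiv), 0 → 25 °C; cold 1 M HCl
Reagents that add atoms: none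
Why: Proposed new method: the alkoxide of 7 displaces one MeS by intramolecular vinylic substitution to give 8 (closest known: closure of 2‑hydroxyaryl α‑oxo ketene dithioacetals to 2‑methylthiochromones), the γ‑carbanion of the dianion of 3 displaces the second MeS by addition–elimination to give 9 (closest known: Junjappa–Ila [3+3] benzannulation), and KOt‑Bu then forms the C8 dienolate whose C4a attacks the ester in a polyketide‑type phloroglucinol‑mode Claisen cyclization that aromatizes with loss of methanol, while C2 is never a reacting centre and C3 is not deprotonated once the pyranone is a dienolate or phenoxide, so (S) is carried through.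

**Step 5**
Reactants: 10 (2S)‑5,7‑dihydroxy‑8‑geranylflavanone
Product: 11 (2S)‑8‑geranyl‑5‑hydroxy‑7‑methoxyflavanone (target)
Conditions: TMSCHN2 (1.2 equiv), MeOH/toluene 1:4, 0 °C → rt
Reagents that add atoms: trimethylsilyldiazomethane C[Si](C)(C)C=[N+]=[N-]
Why: Chemoselective diazoalkane O‑methylation of the more acidic, non‑chelated 7‑OH (the 5‑OH is hydrogen‑bonded to C4=O), under neutral conditions that avoid base‑induced ring opening and so keep C2 intact.

**Compound list**
1 | methyl acetoacetate (methyl 3‑oxobutanoate) | COC(=O)CC(C)=O | starting material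
2 | geranyl bromide, (2E)‑1‑bromo‑3,7‑dimethylocta‑2,6‑diene | BrC/C=C(\C)CCC=C(C)C | starting material
3 | methyl (6E)‑7,11‑dimethyl‑3‑oxododeca‑6,10‑dienoate | COC(=O)CC(=O)CC/C=C(\C)CCC=C(C)C | intermediate
4 | acetone | CC(C)=O | starting material
5 | benzaldehyde | O=Cc1ccccc1 | starting material
6 | (4S)‑4‑hydroxy‑4‑phenylbutan‑2‑one | CC(=O)C[C@H](O)c1ccccc1 | intermediate
7 | (5S)‑5‑hydroxy‑1,1‑bis(methylsulfanyl)‑5‑phenylpent‑1‑en‑3‑one | CSC(SC)=CC(=O)C[C@H](O)c1ccccc1 | intermediate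
8 | (2S)‑6‑(methylsulfanyl)‑2‑phenyl‑2,3‑dihydro‑4H‑pyran‑4‑one | CSC1=CC(=O)C[C@@H](c2ccccc2)O1 | intermediate
9 | methyl (6E)‑7,11‑dimethyl‑3‑oxo‑4‑[(2S)‑4‑oxo‑2‑phenyl‑3,4‑dihydro‑2H‑pyran‑6‑yl]dodeca‑6,10‑dienoate (epimers at C4) | COC(=O)CC(=O)C(C/C=C(\C)CCC=C(C)C)C1=CC(=O)C[C@@H](c2ccccc2)O1 | intermediate
10 | (2S)‑8‑[(2E)‑3,7‑dimethylocta‑2,6‑dien‑1‑yl]‑5,7‑dihydroxy‑2‑phenyl‑2,3‑dihydro‑4H‑chromen‑4‑one | Oc1cc(O)c2c(c1C/C=C(\C)CCC=C(C)C)O[C@H](c1ccccc1)CC2=O | intermediate
11 | (2S)‑8‑[(2E)‑3,7‑dimethylocta‑2,6‑dien‑1‑yl]‑5‑hydroxy‑7‑methoxy‑2‑phenyl‑2,3‑dihydro‑4H‑chromen‑4‑one | COc1cc(O)c2c(c1C/C=C(\C)CCC=C(C)C)O[C@H](c1ccccc1)CC2=O | target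

**Count and risks**
Total steps: 5. Longest linear sequence: 4 (steps 2, 3, 4, 5); step 1 is a one‑step side branch.

Most likely to fail, first: step 4. The hard dianion may add 1,2 to the C4 carbonyl of 8 or deprotonate C3 of 8, which would open the ring by E1cB and erode ee. The Claisen closure onto an ester that belongs to an enolized β‑keto ester may also stall. The fallback sets out from 7 and 2 and comes back at 10, making the rings one at a time without strong base at the ring‑A stage. Compound 7 is cyclized alone (catalytic DBU, CH2Cl2) and 8 is isolated. tert‑Butyl acetoacetate is alkylated with 2 as in step 1 to tert‑butyl (6E)‑7,11‑dimethyl‑3‑oxododeca‑6,10‑dienoate F1. F1 is bis‑silylated (Et3N/TMSCl, then LDA/TMSCl) to (6E)‑1‑tert‑butoxy‑7,11‑dimethyl‑1,3‑bis(trimethylsilyloxy)dodeca‑1,3,6,10‑tetraene F2. TMSOTf‑catalysed vinylogous Mukaiyama addition–elimination of F2 to 8 at −78 °C gives tert‑butyl (6E)‑7,11‑dimethyl‑3‑oxo‑4‑[(2S)‑4‑oxo‑2‑phenyl‑3,4‑dihydro‑2H‑pyran‑6‑yl]dodeca‑6,10‑dienoate F3. Heating F3 in toluene at 110 °C expels tert‑butanol, and the resulting acylketene closes ring A by 6π‑electrocyclization of its dienylketene enol and tautomerization to 10.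

Second: step 3. The free alkoxide may form a xanthate, the enolate may form on the wrong side, or the product may close early to 8 (the last is harmless, since 8 is the first intermediate of step 4). The fallback sets out from 5 and comes back at 7, bypassing 6. Commercial 4,4‑bis(methylsulfanyl)but‑3‑en‑2‑one is silylated (TMSOTf, Et3N) to 1,1‑bis(methylsulfanyl)‑3‑(trimethylsilyloxy)buta‑1,3‑diene F4. A catalytic enantioselective Mukaiyama aldol addition of F4 to 5 (SiCl4 with a chiral bisphosphoramide Lewis base, antipode chosen for Si‑face attack and checked by Mosher analysis) gives 7 after aqueous KF/NaHCO3 work‑up.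

Third: step 5. The 7‑OH sits next to the geranyl group, so methylation may be slow, and forcing it risks touching the 5‑OH or the base‑labile C2 centre. The fallback sets out from 3 and comes back at 11, placing the methyl ether before the annulation. Compound 3 is converted (HC(OMe)3, catalytic H2SO4, MeOH) into methyl (2E,6E)‑3‑methoxy‑7,11‑dimethyldodeca‑2,6,10‑trienoate F5. γ‑Lithiation of F5 (LDA, THF/DMPU, −78 °C) and reaction with 7, pre‑treated with LiHMDS as in step 4, gives methyl (2E,6E)‑3‑methoxy‑7,11‑dimethyl‑4‑[(2S)‑4‑oxo‑2‑phenyl‑3,4‑dihydro‑2H‑pyran‑6‑yl]dodeca‑2,6,10‑trienoate F6 in the flask. KOt‑Bu then closes ring A by the same Claisen aromatization, here helped by the fixed E enol‑ether geometry, and gives 11 directly.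

**Further compounds**
F1 | step 4 | tert‑butyl (6E)‑7,11‑dimethyl‑3‑oxododeca‑6,10‑dienoate | CC(C)(C)OC(=O)CC(=O)CC/C=C(\C)CCC=C(C)C
F2 | step 4 | (6E)‑1‑tert‑butoxy‑7,11‑dimethyl‑1,3‑bis(trimethylsilyloxy)dodeca‑1,3,6,10‑tetraene | CC(C)(C)OC(O[Si](C)(C)C)=CC(O[Si](C)(C)C)=CC/C=C(\C)CCC=C(C)C
F3 | step 4 | tert‑butyl (6E)‑7,11‑dimethyl‑3‑oxo‑4‑[(2S)‑4‑oxo‑2‑phenyl‑3,4‑dihydro‑2H‑pyran‑6‑yl]dodeca‑6,10‑dienoate | CC(C)(C)OC(=O)CC(=O)C(C/C=C(\C)CCC=C(C)C)C1=CC(=O)C[C@@H](c2ccccc2)O1
F4 | step 3 | 1,1‑bis(methylsulfanyl)‑3‑(trimethylsilyloxy)buta‑1,3‑diene | CSC(SC)=CC(=C)O[Si](C)(C)C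
F5 | step 5 | methyl (2E,6E)‑3‑methoxy‑7,11‑dimethyldodeca‑2,6,10‑trienoate | COC(=O)/C=C(/OC)CC/C=C(\C)CCC=C(C)C
F6 | step 5 | methyl (2E,6E)‑3‑methoxy‑7,11‑dimethyl‑4‑[(2S)‑4‑oxo‑2‑phenyl‑3,4‑dihydro‑2H‑pyran‑6‑yl]dodeca‑2,6,10‑trienoate | COC(=O)/C=C(/OC)C(C/C=C(\C)CCC=C(C)C)C1=CC(=O)C[C@@H](c2ccccc2)O1
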